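The readings stem from a simulated flask with constants of no real substance; noise was put on by code.

If the target decays once it is made, a recipe is judged by how long its target waits in the flask, so I began with the rate of that loss.

| flask | starting material | coupling partner | capture agent | remark | time |
|---|---|---|---|---|---|
| Tuesday's | 20 mM | 0.70 equiv | 6 mM | run made earlier |  |
| Thursday's | 13 mM | 0.70 equiv | 6 mM | run made earlier |  |
| Sunday's | 30 mM | 0.70 equiv | 6 mM | run made earlier |  |
| north | 20 mM | 0.700 equiv | 6.00 mM | a single well-mixed tank run continuously and read at steady state, 30 min in it on average |  |
| south | 20 mM (fed, over 30.0 min) | 0.700 equiv | 6.00 mM | a stirred flask in which starting material is dosed at a steady rate over 30.0 min without added volume, worked up at 30 min | 30 min |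
| east | 20 mM | 0.700 equiv (fed, over 30.0 min) | 6.00 mM | a stirred flask in which coupling partner is dosed at a steady rate over 30.0 min without added volume, worked up at 30 min | 30 min |
| north-west | 20 mM | 0.700 equiv | 6.00 mM | everything together in a closed stirred flask, run for 30 min | 30 min |

- Tuesday's (time / min: target / %): 4.00: 47.0; 8.00: 50.1; 12.0: 48.3; 15.0: 42.7; 20.0: 39.1; 25.0: 34.7; 30.0: 31.1
- Thursday's (time / min: target / %): 2.00: 32.3; 6.00: 46.8; 10.0: 49.1; 15.0: 45.4; 20.0: 39.0; 30.0: 31.1; 40.0: 23.1
- Sunday's (time / min: target / %): 5.00: 52.2; 10.0: 51.6; 15.0: 43.2; 20.0: 39.7; 25.0: 34.8; 30.0: 30.6; 40.0: 22.7

(standard deviation of a reading: 1 percentage point)

- the stated concentrations are those of everything mixed, before any reaction; amounts are the same in each set-up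
- the earlier runs were read with a standard deviation of 1 percentage point
- the feed brings no volume worth counting
- the earlier runs were made in a closed, stirred flask

* the set-up with the highest amount of target at the outlet or at the end, in percent of the starting material put in ("none" if the first two lie within 2 percentage points) (north / south / east / north-west / none)
* amount of target at the outlet or at the end, in percent of the starting material put in, north
* amount of target at the outlet or at the end, in percent of the starting material put in, south
* amount of target at the outlet or at the end, in percent of the starting material put in, east
* amount of target at the outlet or at the end, in percent of the starting material put in, north-west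

Thursday's target fell from 31.1% at 30.0 min to 23.1% at 40.0 min, and Sunday's, charged at 30 mM against 13 mM, read 30.6% and 22.7% at those times. The loss therefore looked first order, and from Thursday's pair I read 0.0297 min⁻¹ as the loss constant, the fraction of target lost per minute.

The coupling partner, at 0.700 equiv, is the limiting reagent and caps target at that share of the starting material. Target made evenly over a dose, at once on arrival, keeps the fraction 0.662, so east came to 46.3%. In south, the starting material fed matches the partner's charge at 21.0 min. As a simplifying assumption, I took target as made at once on arrival up to then and as only decaying for the remaining 9.00 min, and this reckoning gave 39.8%. For the north tank, taking the partner as fully turned to target, I reckoned 37.0%, and north-west repeats the recipe of Tuesday's run, which read 31.1%.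

The weak link was "at once" in east. Thursday's first reading puts target at 46.1% of what the partner allows after 2.00 min, which I read as a pseudo-first-order rate of 0.309 min⁻¹ at about 10.9 mM of starting material. Counting one starting material per partner, I reckoned the charge less the partner at 6.00 mM for the end of east, less than that, so I allowed a dose a wait of about 5.87 min. Going round once more with that wait, east fell to 40.2%. I left south unchanged and committed to a tie.

The forecast gave 34% for north, 44% for south, 44% for east and 31% for north-west, best none, since “dosing forms target later”; its south stood above mine, as did its east.

The flask gave 30.9% for north, 39.7% for south, 35.6% for east and 30.3% for north-west, so the best was south.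

    starting material + coupling partner → target (k = 35.0 L mol⁻¹ min⁻¹)
    starting material + coupling partner ⇌ intermediate A (K = 350 L mol⁻¹, k = 3.30 L mol⁻¹ min⁻¹)
    intermediate A ⇌ intermediate B (K = 3.60, k = 0.00850 min⁻¹)
    capture agent + intermediate A → trapped intermediate (k = 0.0940 L mol⁻¹ min⁻¹)
    target → over-reaction product (k = 0.0280 min⁻¹)
    2 starting material → self-condensation product (k = 0.680 L mol⁻¹ min⁻¹)

East came in 4.6 percentage points below my reckoning. There the starting material stood as high as 20.0 mM, where its first half-life by self-condensation alone is 36.8 min, not far above the dose of 30.0 min, and at 30.0 min east held 26.6% as self-condensation product against 1.90% in south.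

Reading south on to 80 min, the loss constant leaves 8.98% of the charge as target out of what stood at 30.0 min, before any target made later is counted. The computed flask holds 11.4%.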